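Follow the enzyme.

| setting | autumn | dawn | midnight | summer |
|---|---|---|---|---|
| starting material | 0.10 M (in portions, 2, over 25 s) | 0.10 M | 0.10 M | 0.10 M (fed, over 25 s) |
| second substrate | 1.00 equiv | 1.00 equiv | 1.00 equiv (fed, over 25 s) | 1.00 equiv |
| free enzyme | 0.02 mol% | 0.02 mol% | 0.02 mol% | 0.02 mol% |
| time | 30 s | 30 s | 30 s | 30 s |
| remark | first portion at the start, last at 25 s | everything together at the start | all else is in the flask from the start; the feed brings no volume worth counting | all else is in the flask from the start; the feed brings no volume worth counting |

    starting material + free enzyme ⇌ first complex (K1 = 7.0 L mol⁻¹, k1 = 3.9 × 10⁵ L mol⁻¹ s⁻¹)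
    first complex ⇌ loaded enzyme + first product (K2 = 0.30 M, k2 = 460 s⁻¹)
    second substrate + loaded enzyme ⇌ second complex (K3 = 140 L mol⁻¹, k3 = 3.2 × 10⁵ L mol⁻¹ s⁻¹)
    second complex → free enzyme + target (k4 = 3700 s⁻¹)
    target + free enzyme ⇌ isomer of the product + free enzyme, rate k5*[free enzyme]*[target] forward; the back reaction follows from the equilibrium constant (K5 = 2.4, k5 = 390 L mol⁻¹ s⁻¹)

- the flask that comes out highest in amount of target, in percent of the starting material charged, or "all alike" when all lie within 1.5 percentage points (autumn / dawn / midnight / summer / all alike)
- target at the end, in percent of the starting material charged, autumn
- target at the end, in percent of the starting material charged, dawn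
- target at the end, in percent of the starting material charged, midnight
- target at the end, in percent of the starting material charged, summer

Take dawn first, where nothing waits outside the flask. In the first instants free enzyme meets starting material. First complex falls back at 55700 s⁻¹, far faster than it loses first product at 460 s⁻¹. So binding in dawn sits near equilibrium, and at the start first complex holds 41.2 % of the enzyme.

Call the binding and the loss of first product the loading stage. Its Michaelis constant, K, is 144 mM, and its constant at low starting material is 3190 L mol⁻¹ s⁻¹. The unloading stage, second substrate onto loaded enzyme and on to target, has a net constant of 1.98 × 10⁵ L mol⁻¹ s⁻¹, much larger than the loading one. So I take loading as the rate-limiting step and leave out the return of first product.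

Now integrate that one rate in closed form. Let x be the fraction of starting material still free in dawn, and s the charge over K, here 0.694. Then ln(1/x) + s(1 − x) = θ. Here θ is the catalyst dose, the loading constant times the enzyme charged times the time, 1.92.

For the middle of dawn, set x to 0.5: the equation puts that point at 16.3 s. For the end, put guesses back into the equation. They run 14.7 %, 26.6 %, 24.5 %, 24.9 %. By my reckoning first complex then holds about 14.8 % of the enzyme.

Late in dawn the isomerisation begins to count. Taken forward alone, with the enzyme as charged, step 5 gives target a half-life of 89 s in dawn, and if I count the target as present for 0.5 of the run, I reckon it loses 11.7 %. My figure for target in dawn is 66.4 %.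

In midnight the feed of second substrate brings 4.00 mM s⁻¹, a little more than the 3.77 mM s⁻¹ that loading demands at the start. So I place midnight close to dawn. In summer and autumn some of the starting material enters only later, so I place both lower, without a figure.

The forecast named dawn and gave 44.5 % for autumn, 67 % for dawn, 64 % for midnight and 49 % for summer. For dawn that differs a little from my figure. Its ground, speaking of starting material, was that “withholding it (summer, autumn) costs far more conversion than withholding the fast-consumed second substrate (midnight)”.

The simulation puts dawn highest, with 44.6 % for autumn, 66.4 % for dawn, 64.4 % for midnight and 49.5 % for summer.

Dawn kept 27 % of its starting material, which reads back as a dose of 1.82 against 1.92. The neighbour of dawn with 0.034 mol% of free enzyme has a dose of 3.26, so the equation leaves 7.30 %, and that flask kept 8.8 %. Take away the undoing of first complex and the gap in target between dawn and autumn narrows: it is 22 percentage points in the run as it stands and 11 points without the undoing.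

The rate constants were set for the occasion, and the outcome is calculated.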